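The numbers in the tables are simulated on assumed constants, noise included.

The vessel is closed, stirred and held at one temperature, and the substrate in it falls fast at first and then crawls. What to watch on a repeat is how that crawl depends on the charge.

| flask | substrate | coupling partner | target | time |
|---|---|---|---|---|
| cedar | 200 mM | 240 mM |  |  |
| elm | 120 mM | 160 mM |  |  |
| oak | 200 mM | 360 mM |  |  |
| maple | 200 mM | 240 mM | 60.0 mM |  |
| alder | 600 mM | 720 mM |  | 37 min |

| run | time / min | [substrate] / mM |
|---|---|---|
| cedar run | 2.1 | 173.6 |
| cedar run | 6.4 | 151.9 |
| cedar run | 12 | 136.9 |
| cedar run | 19 | 125.3 |
| cedar run | 28 | 113.5 |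
| cedar run | 37 | 105.9 |
| elm run | 2.1 | 108.1 |
| elm run | 6.4 | 96.5 |
| elm run | 12 | 88.8 |
| elm run | 19 | 82.0 |
| elm run | 28 | 76.5 |
| elm run | 37 | 71.4 |
| oak run | 2.1 | 167.4 |
| oak run | 6.4 | 145.1 |
| oak run | 12 | 131.8 |
| oak run | 19 | 120.2 |
| oak run | 28 | 109.8 |
| oak run | 37 | 102.7 |
| maple run | 2.1 | 172.5 |
| maple run | 6.4 | 152.8 |
| maple run | 12 | 138.2 |
| maple run | 19 | 126.1 |
| maple run | 28 | 115.2 |
| maple run | 37 | 108.3 |

(scatter of a reading: 0.6 mM)

* order of the initial rate in [coupling partner], near the charge of the cedar run, the rate being that where two percent of its substrate are target
* order of the initial rate in [substrate], near the charge of the cedar run, the rate being that where two percent of its substrate are target (one fixed amount of target, the same in the runs compared)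
* substrate in the alder run at 37 min, as a share of the substrate charged

- Overall: substrate + coupling partner -> target.
- Constant volume, constant temperature.
- "The second partner" is coupling partner.
- An order is taken over about fifteen percent of the charge, up and down.

Two chemists read the crawl differently. The first keeps a clock in minutes: something fades at its own pace, whatever the flask. Her best evidence is oak against cedar, which have equal substrate and 1.50 times the coupling partner in oak. From 12 min to 37 min, ln of the [substrate] ratio is 0.249 in oak and 0.257 in cedar, about the same, as if the partner charge had been forgotten.

The second chemist says that if each step is overall second-order, a flask with each species charged at c times its cedar charge shows at time t the substrate share cedar shows at c·t. For alder, with 3.00 times the cedar charge of both species, the reach, clock time multiplied by that c, is 111 min. His test is elm, whose c, the geometric mean of its two charge ratios, is 0.632. Elm at 19 min has a reach of 12.0 min, and its substrate share there, 68.3%, sits beside 68.5% in cedar at 12 min. Cedar at 19 min shows 62.6%. On his view rates scale as c², so the two orders add to about two, and each stands near 1.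

My own reckoning for alder follows him. The fall of ln[substrate] per unit of ln t in the cedar readings rises from 0.120 over the first two readings to 0.252 over the last three. Continued straight in ln t to the middle of the gap up to the reach, it becomes 0.312, which by my estimate leaves alder at 37 min with 37.6% of its substrate charge.

The forecast stands on the clock side, holding that “the partner speeds the reaction but probably also speeds catalyst death”. It gives 0.7 for the partner, 1.1 for substrate and 37% for alder. Its orders add to 1.80, less than 2, so the dispute is over the partner order.

The flask gives 1.0 for the partner, 1.2 for substrate and 35.1% for alder.

    substrate + coupling partner → target (0.4056 /M/min)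
    target + coupling partner → side product (0.1674 /M/min)
    2 coupling partner → lost reagent (1.500 /M/min)
    2 substrate → homo dimer (0.03144 /M/min)

Where two percent of cedar's substrate have turned, the oak rate is 1.5 times cedar's, the partner ratio itself, while the clock keeps its ground in the readings from 12 min to 37 min, where those two flasks lose alike. Alder's 35.1% is the share at a reach of 111 min. In elm, target comes to a quarter of the elm substrate charge at 60.2 min, a reach of 38.0 min; where two percent of cedar's substrate have turned, c² takes cedar's 16 mM/min to 6.39 mM/min, and the elm rate stands at 5.6 mM/min.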